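**Assumption:** the target has no stereocentre and no stereogenic double bond, so it is one achiral compound and no enantiocontrol is needed. The stereocentres that appear in intermediates 13 and 15 are racemic and are erased later.

**Retrosynthetic overview**
- Target ⇐ global O-debenzylation of its pentabenzyl ether ⇐ C=O → CH2 deoxygenation of a fully benzyl-protected deoxybenzoin.
- Deoxybenzoin ⇐ decarboxylation of a β-keto ester ⇐ crossed Claisen condensation of a ring-A arylacetate enolate with a ring-B salicylate ester; this forms the bibenzyl C–C bond.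
- Ring-A arylacetate ⇐ twofold Negishi benzylation of a 2,6-dibromide ⇐ NBS dibromination ⇐ 3,5-dimethoxyphenylacetic acid (mono-demethylation, esterification, benzylation).
- Ring-B ester ⇐ Negishi benzylation of O-benzylated methyl 5-bromosalicylate; one benzylzinc reagent, from 4-(benzyloxy)benzyl chloride, supplies all three p-oxybenzyl groups.
- No ring is constructed: all five benzene rings come from commercial aromatics.

**Route**

Step 1
Reactants: 1 4-(benzyloxy)benzyl chloride
Product: 2 [4-(benzyloxy)benzyl]zinc chloride (titrated THF solution, LiCl complex)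
Conditions: Zn dust (activated with BrCH2CH2Br, TMSCl), LiCl, THF, 25 °C; titrate with I2
Reagents that add atoms: zinc, [Zn]
Why: LiCl-mediated direct zinc insertion into a benzylic chloride gives the benzylzinc reagent with little Wurtz coupling and tolerates the aryl benzyl ether.

Step 2
Reactants: 3 methyl 5-bromo-2-hydroxybenzoate
Product: 4 methyl 2-(benzyloxy)-5-bromobenzoate
Conditions: BnBr, K2CO3, DMF, 60 °C
Reagents that add atoms: benzyl bromide, BrCc1ccccc1
Why: Williamson ether synthesis on the salicylate phenol, with a base too weak to harm the methyl ester.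

Step 3
Reactants: 4 methyl 2-(benzyloxy)-5-bromobenzoate; 2 [4-(benzyloxy)benzyl]zinc chloride (1.3 equiv)
Product: 5 methyl 2-(benzyloxy)-5-[4-(benzyloxy)benzyl]benzoate
Conditions: Pd(OAc)2 (2 mol%), SPhos (4 mol%), THF, 25 → 50 °C
Reagents that add atoms: none
Why: Negishi sp3–sp2 cross-coupling of a benzylzinc with an unhindered aryl bromide is fast with Pd/SPhos, and the ester is inert to organozinc.

Step 4
Reactants: 6 3,5-dimethoxyphenylacetic acid
Product: 7 3-hydroxy-5-methoxyphenylacetic acid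
Conditions: NaSEt (4 equiv), DMF, 130 °C; then aq HCl
Reagents that add atoms: none
Why: Thiolate SN2 O-demethylation of an aryl methyl ether stops after one of the two equivalent methyl groups, because the phenoxide formed deactivates the second ether.

Step 5
Reactants: 7 3-hydroxy-5-methoxyphenylacetic acid
Product: 8 methyl (3-hydroxy-5-methoxyphenyl)acetate
Conditions: MeOH, H2SO4 (cat.), reflux
Reagents that add atoms: methanol, CO
Why: Fischer esterification converts the carboxylic acid selectively and leaves the phenol free.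

Step 6
Reactants: 8 methyl (3-hydroxy-5-methoxyphenyl)acetate
Product: 9 methyl [3-(benzyloxy)-5-methoxyphenyl]acetate
Conditions: BnBr, K2CO3, acetone, reflux
Reagents that add atoms: benzyl bromide, BrCc1ccccc1
Why: Williamson etherification of the phenol; carbonate cannot deprotonate the ester α-CH2, so no C-alkylation occurs.

Step 7
Reactants: 9 methyl [3-(benzyloxy)-5-methoxyphenyl]acetate
Product: 10 methyl [3-(benzyloxy)-2,6-dibromo-5-methoxyphenyl]acetate
Conditions: NBS (2.05 equiv), MeCN, 0 °C → rt, dark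
Reagents that add atoms: N-bromosuccinimide, O=C1CCC(=O)N1Br
Why: Electrophilic aromatic bromination goes to C-2 and C-6, each para to one oxygen, as in the usual 2,6-dihalogenation of 3,5-dialkoxyphenyl compounds, and leaves C-4 between the two ethers untouched.

Step 8
Reactants: 10 methyl [3-(benzyloxy)-2,6-dibromo-5-methoxyphenyl]acetate; 2 [4-(benzyloxy)benzyl]zinc chloride (3 equiv)
Product: 11 methyl 2-[3-(benzyloxy)-2,6-bis[4-(benzyloxy)benzyl]-5-methoxyphenyl]acetate
Conditions: Pd(OAc)2 (5 mol%), SPhos (10 mol%), THF, 60 °C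
Reagents that add atoms: none
Why: Twofold Negishi coupling, in which SPhos enables oxidative addition and reductive elimination at the di-ortho-substituted electron-rich C–Br bonds and the benzylzinc neither deprotonates nor attacks the ester.

Step 9
Reactants: 11 methyl 2-[3-(benzyloxy)-2,6-bis[4-(benzyloxy)benzyl]-5-methoxyphenyl]acetate; 5 methyl 2-(benzyloxy)-5-[4-(benzyloxy)benzyl]benzoate (1.1 equiv)
Product: 13 methyl 2-[3-(benzyloxy)-2,6-bis[4-(benzyloxy)benzyl]-5-methoxyphenyl]-3-[2-(benzyloxy)-5-[4-(benzyloxy)benzyl]phenyl]-3-oxopropanoate (racemic), via lithium ester enolate 12 (not isolated)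
Conditions: LiHMDS (2.3 equiv), THF, −78 °C; then 5, −78 °C → rt; aq NH4Cl
Reagents that add atoms: none
Why: Crossed Claisen condensation in which only 11 can form an enolate, the non-enolisable ester 5 is the acyl acceptor, and the second equivalent of base drives the equilibrium by deprotonating the β-keto ester; the new stereocentre is racemic and is erased in step 10.

Step 10
Reactants: 13 β-keto ester
Product: 14 1-[2-(benzyloxy)-5-[4-(benzyloxy)benzyl]phenyl]-2-[3-(benzyloxy)-2,6-bis[4-(benzyloxy)benzyl]-5-methoxyphenyl]ethan-1-one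
Conditions: LiCl (2 equiv), DMSO–H2O, 130 °C
Reagents that add atoms: none
Why: Krapcho dealkoxycarbonylation, in which chloride demethylates the β-keto methyl ester and the carboxylate loses CO2 under near-neutral conditions that avoid retro-Claisen cleavage.

Step 11
Reactants: 14 deoxybenzoin ketone
Product: 15 1-[2-(benzyloxy)-5-[4-(benzyloxy)benzyl]phenyl]-2-[3-(benzyloxy)-2,6-bis[4-(benzyloxy)benzyl]-5-methoxyphenyl]ethan-1-ol (racemic)
Conditions: NaBH4, THF–MeOH, 0 °C → rt
Reagents that add atoms: none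
Why: Borohydride reduction of the aryl ketone gives the benzylic alcohol as a racemate, whose stereocentre is removed in step 12.

Step 12
Reactants: 15 benzylic alcohol
Product: 16 1-(benzyloxy)-2,4-bis[4-(benzyloxy)benzyl]-3-[2-[2-(benzyloxy)-5-[4-(benzyloxy)benzyl]phenyl]ethyl]-5-methoxybenzene
Conditions: Et3SiH (3 equiv), TFA (5 equiv), CH2Cl2, 0 °C
Reagents that add atoms: none
Why: Ionic hydrogenation, in which TFA ionises the ortho-alkoxybenzylic alcohol to a stabilised cation that Et3SiH reduces to CH2; plain aryl benzyl ethers survive cold TFA.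

Step 13
Reactants: 16 pentabenzyl ether
Product: 17 3-[2-[2-hydroxy-5-(4-hydroxybenzyl)phenyl]ethyl]-2,4-bis(4-hydroxybenzyl)-5-methoxyphenol (target, CNP0134121.0)
Conditions: H2 (1 atm), 10% Pd/C, THF–MeOH, rt
Reagents that add atoms: none
Why: Catalytic hydrogenolysis cleaves all five O-benzyl ethers, while the aryl methyl ether and the diarylmethane and bibenzyl C–C bonds are inert.

**Compound list**
1 | 4-(benzyloxy)benzyl chloride | ClCc1ccc(OCc2ccccc2)cc1 | starting material
2 | [4-(benzyloxy)benzyl]zinc chloride | Cl[Zn]Cc1ccc(OCc2ccccc2)cc1 | intermediate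
3 | methyl 5-bromo-2-hydroxybenzoate | COC(=O)c1cc(Br)ccc1O | starting material
4 | methyl 2-(benzyloxy)-5-bromobenzoate | COC(=O)c1cc(Br)ccc1OCc1ccccc1 | intermediate
5 | methyl 2-(benzyloxy)-5-[4-(benzyloxy)benzyl]benzoate | COC(=O)c1cc(Cc2ccc(OCc3ccccc3)cc2)ccc1OCc1ccccc1 | intermediate
6 | 3,5-dimethoxyphenylacetic acid | COc1cc(CC(=O)O)cc(OC)c1 | starting material
7 | 3-hydroxy-5-methoxyphenylacetic acid | COc1cc(O)cc(CC(=O)O)c1 | intermediate
8 | methyl (3-hydroxy-5-methoxyphenyl)acetate | COC(=O)Cc1cc(O)cc(OC)c1 | intermediate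
9 | methyl [3-(benzyloxy)-5-methoxyphenyl]acetate | COC(=O)Cc1cc(OC)cc(OCc2ccccc2)c1 | intermediate
10 | methyl [3-(benzyloxy)-2,6-dibromo-5-methoxyphenyl]acetate | COC(=O)Cc1c(Br)c(OC)cc(OCc2ccccc2)c1Br | intermediate
11 | methyl 2-[3-(benzyloxy)-2,6-bis[4-(benzyloxy)benzyl]-5-methoxyphenyl]acetate | COC(=O)Cc1c(Cc2ccc(OCc3ccccc3)cc2)c(OC)cc(OCc2ccccc2)c1Cc1ccc(OCc2ccccc2)cc1 | intermediate
12 | lithium ester enolate of 11 (not isolated) | [Li]OC(OC)=Cc1c(Cc2ccc(OCc3ccccc3)cc2)c(OC)cc(OCc2ccccc2)c1Cc1ccc(OCc2ccccc2)cc1 | intermediate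
13 | methyl 2-[3-(benzyloxy)-2,6-bis[4-(benzyloxy)benzyl]-5-methoxyphenyl]-3-[2-(benzyloxy)-5-[4-(benzyloxy)benzyl]phenyl]-3-oxopropanoate (racemic) | COC(=O)C(C(=O)c1cc(Cc2ccc(OCc3ccccc3)cc2)ccc1OCc1ccccc1)c1c(Cc2ccc(OCc3ccccc3)cc2)c(OC)cc(OCc2ccccc2)c1Cc1ccc(OCc2ccccc2)cc1 | intermediate
14 | 1-[2-(benzyloxy)-5-[4-(benzyloxy)benzyl]phenyl]-2-[3-(benzyloxy)-2,6-bis[4-(benzyloxy)benzyl]-5-methoxyphenyl]ethan-1-one | O=C(Cc1c(Cc2ccc(OCc3ccccc3)cc2)c(OC)cc(OCc2ccccc2)c1Cc1ccc(OCc2ccccc2)cc1)c1cc(Cc2ccc(OCc3ccccc3)cc2)ccc1OCc1ccccc1 | intermediate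
15 | 1-[2-(benzyloxy)-5-[4-(benzyloxy)benzyl]phenyl]-2-[3-(benzyloxy)-2,6-bis[4-(benzyloxy)benzyl]-5-methoxyphenyl]ethan-1-ol (racemic) | OC(Cc1c(Cc2ccc(OCc3ccccc3)cc2)c(OC)cc(OCc2ccccc2)c1Cc1ccc(OCc2ccccc2)cc1)c1cc(Cc2ccc(OCc3ccccc3)cc2)ccc1OCc1ccccc1 | intermediate
16 | 1-(benzyloxy)-2,4-bis[4-(benzyloxy)benzyl]-3-[2-[2-(benzyloxy)-5-[4-(benzyloxy)benzyl]phenyl]ethyl]-5-methoxybenzene | COc1cc(OCc2ccccc2)c(Cc2ccc(OCc3ccccc3)cc2)c(CCc2cc(Cc3ccc(OCc4ccccc4)cc3)ccc2OCc2ccccc2)c1Cc1ccc(OCc2ccccc2)cc1 | intermediate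
17 | 3-[2-[2-hydroxy-5-(4-hydroxybenzyl)phenyl]ethyl]-2,4-bis(4-hydroxybenzyl)-5-methoxyphenol | COc1cc(O)c(Cc2ccc(O)cc2)c(CCc2cc(Cc3ccc(O)cc3)ccc2O)c1Cc1ccc(O)cc1 | target

**Totals**
Total step count: 13. Longest linear sequence: 10 steps (6 → 17, steps 4–13).

**Three steps most likely to fail, with fallbacks**

Step 8 (twofold Negishi coupling at two di-ortho-substituted C–Br bonds; it may stall at mono-coupling or give protodebromination). The fallback sets out from 9 and bypasses the dibromide. Commercial 4-(benzyloxy)benzyl alcohol is converted with Cl3CCN and catalytic DBU in CH2Cl2 into 4-(benzyloxy)benzyl 2,2,2-trichloroacetimidate F1. Two and a quarter equivalents of F1 with catalytic TMSOTf in CH2Cl2 at −40 → 0 °C then benzylate 9 twice in a Friedel–Crafts reaction at C-2 and C-6, the same para-to-oxygen positions that halogenation selects. Regiochemistry is less certain here, so C-4-benzylated and over-alkylated material must be removed by chromatography. The fallback comes back to the route at 11.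

Step 9 (crossed Claisen between a hindered arylacetate enolate and an ortho-substituted benzoate; the ester may be too poor an electrophile). The fallback sets out from 5 and replaces the ester acceptor by an aldehyde. LiAlH4 in THF at 0 °C gives {2-(benzyloxy)-5-[4-(benzyloxy)benzyl]phenyl}methanol F2, and MnO2 in CH2Cl2 oxidises it to 2-(benzyloxy)-5-[4-(benzyloxy)benzyl]benzaldehyde F3. Aldol addition of the lithium enolate 12 (from 11 and LiHMDS at −78 °C) to F3 gives methyl 2-[3-(benzyloxy)-2,6-bis[4-(benzyloxy)benzyl]-5-methoxyphenyl]-3-[2-(benzyloxy)-5-[4-(benzyloxy)benzyl]phenyl]-3-hydroxypropanoate F4 as a diastereomer mixture. Dess–Martin periodinane buffered with NaHCO3 in CH2Cl2 oxidises F4 to the β-keto ester, so the fallback comes back to the route at 13.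

Step 12 (strong acid with five aryl benzyl ethers and very electron-rich rings; Friedel–Crafts side reactions of the benzylic cation or benzyl migration are possible). The fallback sets out from 15 and avoids acid. MsCl and Et3N in CH2Cl2 at 0 °C give 1-[2-(benzyloxy)-5-[4-(benzyloxy)benzyl]phenyl]-2-[3-(benzyloxy)-2,6-bis[4-(benzyloxy)benzyl]-5-methoxyphenyl]ethyl methanesulfonate F5, which is not isolated. DBU in toluene at 60 °C eliminates it to the (E)-stilbene 1-(benzyloxy)-2,4-bis[4-(benzyloxy)benzyl]-3-[(E)-2-[2-(benzyloxy)-5-[4-(benzyloxy)benzyl]phenyl]ethenyl]-5-methoxybenzene F6. Hydrogenation of F6 under the step 13 conditions saturates the alkene and removes all five benzyl groups in one operation, so the fallback comes back to the route at 17.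

**Further compounds**
F1 | step 8 | 4-(benzyloxy)benzyl 2,2,2-trichloroacetimidate | N=C(OCc1ccc(OCc2ccccc2)cc1)C(Cl)(Cl)Cl
F2 | step 9 | {2-(benzyloxy)-5-[4-(benzyloxy)benzyl]phenyl}methanol | OCc1cc(Cc2ccc(OCc3ccccc3)cc2)ccc1OCc1ccccc1
F3 | step 9 | 2-(benzyloxy)-5-[4-(benzyloxy)benzyl]benzaldehyde | O=Cc1cc(Cc2ccc(OCc3ccccc3)cc2)ccc1OCc1ccccc1
F4 | step 9 | methyl 2-[3-(benzyloxy)-2,6-bis[4-(benzyloxy)benzyl]-5-methoxyphenyl]-3-[2-(benzyloxy)-5-[4-(benzyloxy)benzyl]phenyl]-3-hydroxypropanoate (racemic diastereomer mixture) | COC(=O)C(C(O)c1cc(Cc2ccc(OCc3ccccc3)cc2)ccc1OCc1ccccc1)c1c(Cc2ccc(OCc3ccccc3)cc2)c(OC)cc(OCc2ccccc2)c1Cc1ccc(OCc2ccccc2)cc1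
F5 | step 12 | 1-[2-(benzyloxy)-5-[4-(benzyloxy)benzyl]phenyl]-2-[3-(benzyloxy)-2,6-bis[4-(benzyloxy)benzyl]-5-methoxyphenyl]ethyl methanesulfonate (racemic) | CS(=O)(=O)OC(Cc1c(Cc2ccc(OCc3ccccc3)cc2)c(OC)cc(OCc2ccccc2)c1Cc1ccc(OCc2ccccc2)cc1)c1cc(Cc2ccc(OCc3ccccc3)cc2)ccc1OCc1ccccc1
F6 | step 12 | 1-(benzyloxy)-2,4-bis[4-(benzyloxy)benzyl]-3-[(E)-2-[2-(benzyloxy)-5-[4-(benzyloxy)benzyl]phenyl]ethenyl]-5-methoxybenzene | COc1cc(OCc2ccccc2)c(Cc2ccc(OCc3ccccc3)cc2)c(/C=C/c2cc(Cc3ccc(OCc4ccccc4)cc3)ccc2OCc2ccccc2)c1Cc1ccc(OCc2ccccc2)cc1
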